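**Retrosynthetic overview**

- The target is traced back (desilylation, α-methylenation, decarboxylation) to a 15-ketone whose bicyclo[3.2.1]octene (rings C and D) is cut at C15–C16 and C11–C12 together. The forward reaction is a formal [3+2] annulation of a donor–acceptor cyclopropane on C13 (C12 silyloxy donor, C16 benzyl ester acceptor) with a benzyl dienol ether (C15=C11) on C9.
- Enabling feature: the cyclopentane ring C11–C12–C13–C16–C15 carries oxygen on C12 and on C15 and an enolizable carbon C16, so C12/C13/C16 is a 1,3-donor/acceptor triad facing the two-carbon enol unit C11/C15. The ring B alkene C8=C9 makes C11 the α-carbon of a dienol ether and holds C11 and C14 cis, so the six-membered ring C9–C8–C14–C13–C12–C11 can close first.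
- Both side chains grow from the two ester carbons (C11, C14) of a Diels–Alder adduct of dimethyl acetylenedicarboxylate with a ring A vinylcyclohexene. The C1 carbinol (CBS reduction) relays stereocontrol to C10, C5 and C6; C13 is set by asymmetric cyclopropanation.
- Order of ring formation: ring A (from a cyclohexenone), ring B (Diels–Alder), temporary cyclopropane, then rings C and D together in the key step.

Key step: step 19

Remark: terpenoid numbering is used from compound 9 on (C1 acetate carbon, C4 gem-dimethyl, C10 with methyl C20, C8=C9 ring B alkene, C11 and C13 bridgeheads, C12 carbinol bridge, C14 methylene, C15 ketone, C16=C17 methylene), α means the decalin face that carries C20, and the sense of induction of the copper bis(oxazoline) catalyst in step 14 is assumed and would be fixed on a model (enantiomeric ligand if opposite).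

**Route**

Step 1
Reactants: 1 3-ethoxy-2-methylcyclohex-2-en-1-one
Product: 3 3-ethoxy-2,6,6-trimethylcyclohex-2-en-1-one, via monomethylated enone 2 (not isolated)
Conditions: LiN(i-Pr)2, THF, −78 °C, then MeI; second portion of LiN(i-Pr)2, then MeI, −78 to 0 °C, same flask
Reagents that add atoms: iodomethane, CI
Why: Kinetic α'-deprotonation of the vinylogous ester (Stork–Danheiser alkylation) carried out twice should place both methyl groups on C6, and no stereocentre remains.

Step 2
Reactants: 3 3-ethoxy-2,6,6-trimethylcyclohex-2-en-1-one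
Product: 5 2,4,4-trimethyl-3-vinylcyclohex-2-en-1-one, via tertiary allylic alkoxide 4 (not isolated)
Conditions: CH2=CHMgBr, CeCl3, THF, −78 to 0 °C; then 1 M HCl, rt
Reagents that add atoms: vinylmagnesium bromide, C=C[Mg]Br; water, O
Why: 1,2-Addition to the vinylogous ester carbonyl followed by acid hydrolysis (Stork–Danheiser transposition) should give the transposed 3-vinyl enone, which is achiral.

Step 3
Reactants: 5 2,4,4-trimethyl-3-vinylcyclohex-2-en-1-one
Product: 6 (S)-2,4,4-trimethyl-3-vinylcyclohex-2-en-1-ol
Conditions: (R)-2-methyl-CBS-oxazaborolidine (cat.), catecholborane, toluene, −78 °C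
Reagents that add atoms: none
Why: In this Corey–Bakshi–Shibata reduction the fully substituted alkene side acts as the large group, so the (R)-catalyst should deliver hydride to the face that gives the (S)-carbinol, and catecholborane leaves the diene untouched.

Step 4
Reactants: 6 (S)-2,4,4-trimethyl-3-vinylcyclohex-2-en-1-ol
Product: 7 (S)-1-(4-methoxybenzyloxy)-2,4,4-trimethyl-3-vinylcyclohex-2-ene
Conditions: NaH, 4-MeOC6H4CH2Cl, Bu4NI (cat.), THF/DMF, 0 °C to rt
Reagents that add atoms: 4-methoxybenzyl chloride, COc1ccc(CCl)cc1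
Why: A Williamson etherification protects the carbinol without touching the stereocentre.

Step 5
Reactants: 7 (S)-1-(4-methoxybenzyloxy)-2,4,4-trimethyl-3-vinylcyclohex-2-ene; 8 dimethyl acetylenedicarboxylate
Product: 9 dimethyl 1α-(4-methoxybenzyloxy)-4,4,10α-trimethyldecalin-5,8-diene-8,9-dicarboxylate
Conditions: 8, toluene, 110 °C, sealed tube, BHT (cat.)
Reagents that add atoms: none
Why: The thermal Diels–Alder reaction of 2,6,6-trimethyl-1-vinylcyclohexene-type dienes with this alkyne is a known entry to such decalins; the allylic ether sits pseudo-axial (A(1,2) strain with the ring methyl), so the dienophile should add to the opposite face and leave the C10 methyl cis to the C1 oxygen.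

Step 6
Reactants: 9 the diene diester
Product: 10 dimethyl 6β-hydroxy-1α-(4-methoxybenzyloxy)-4,4,10α-trimethyl-5β-H-decal-8-ene-8,9-dicarboxylate
Conditions: BH3·THF, THF, 0 °C; then 30% H2O2, aq. NaOAc, 0 °C to rt
Reagents that add atoms: hydrogen peroxide, OO
Why: Hydroboration–oxidation should engage only the trisubstituted C5=C6 bond (the diester alkene is electron-poor), with boron on C6 and syn addition from the β face away from C20, which sets the trans ring fusion (5β-H).

Step 7
Reactants: 10 the 6β-alcohol
Product: 11 dimethyl 1α-(4-methoxybenzyloxy)-4,4,10α-trimethyl-6-oxo-5β-H-decal-8-ene-8,9-dicarboxylate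
Conditions: Dess–Martin periodinane, NaHCO3, CH2Cl2, rt
Reagents that add atoms: none
Why: Dess–Martin oxidation under buffered conditions gives the ketone, and any cis-fused material can equilibrate through the enol to the trans-decalone.

Step 8
Reactants: 11 the 6-ketone diester
Product: 12 8,9-bis(hydroxymethyl)-1α-(4-methoxybenzyloxy)-4,4,10α-trimethyl-5β-H-decal-8-en-6α-ol (6α,11,14-triol)
Conditions: i-Bu2AlH (excess), CH2Cl2, −78 to 0 °C; aq. KNaC4H4O6 work-up
Reagents that add atoms: none
Why: Hydride reduction by i-Bu2AlH should attack the ketone from the β face, because the α face is blocked by the axial C20 and 4α methyl groups, giving the axial 6α-carbinol, and should reduce both conjugated esters 1,2 to the allylic alcohols.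

Step 9
Reactants: 12 the triol
Product: 13 11,14-O-(4-methoxybenzylidene) acetal of 12 (2-aryl-4,7-dihydro-1,3-dioxepine, epimers at the acetal carbon)
Conditions: 4-MeOC6H4CH(OMe)2, pyridinium p-toluenesulfonate (cat.), CH2Cl2, rt
Reagents that add atoms: 4-methoxybenzaldehyde dimethyl acetal, COc1ccc(C(OC)OC)cc1
Why: Transacetalization ties the two cis-disposed primary allylic hydroxyls into a seven-membered acetal, while the hindered axial C6 hydroxyl does not take part.

Step 10
Reactants: 13 the cyclic acetal
Product: 14 11-O-(4-methoxybenzyl) ether with free 14-OH and 6α-OH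
Conditions: i-Bu2AlH, CH2Cl2, −78 to 0 °C; aq. KNaC4H4O6 work-up
Reagents that add atoms: none
Why: In this reductive acetal opening aluminium should coordinate the less hindered O14 (O11 lies next to the quaternary C10), so that the C–O14 bond breaks and the benzyl-type ether stays on O11.

Step 11
Reactants: 14 the C14 alcohol
Product: 15 14-bromide of 14
Conditions: CBr4, PPh3, 2,6-lutidine, CH2Cl2, 0 °C; used at once
Reagents that add atoms: carbon tetrabromide, BrC(Br)(Br)Br
Why: The Appel reaction should convert only the primary allylic hydroxyl; the axial C6 hydroxyl is too hindered, and it cannot displace the bromide because the ether formed would hold a bridgehead alkene.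

Step 12
Reactants: 15 the allylic bromide; 16 acetaldehyde N,N-dimethylhydrazone
Product: 18 C8-(3-oxopropyl) aldehyde (chain C14–C13–C12 with the aldehyde at C12), via alkylated hydrazone 17 (not isolated)
Conditions: 16, LiN(i-Pr)2, THF, 0 °C; then 15, −78 to 0 °C; then aq. oxalic acid, Et2O, rt
Reagents that add atoms: water, O
Why: Alkylation of the lithiated hydrazone (azaenolate alkylation) at the primary allylic bromide, followed by mild hydrolysis, adds the two-carbon aldehyde unit without forming a stereocentre.

Step 13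
Reactants: 18 the aldehyde
Product: 19 (Z)-12-(tert-butyldimethylsilyloxy) enol ether (C12=C13) with 6α-silyl ether
Conditions: t-BuMe2SiOTf, Et3N, CH2Cl2, −78 °C to rt
Reagents that add atoms: tert-butyldimethylsilyl triflate, CC(C)(C)[Si](C)(C)OS(=O)(=O)C(F)(F)F
Why: Soft enolization with the silyl triflate (silyl enol ether formation) should give mainly the (Z)-enol ether, and the same reagent silylates the hindered C6 hydroxyl.

Step 14
Reactants: 19 the silyl enol ether; 20 benzyl diazoacetate
Product: 21 benzyl 2-(tert-butyldimethylsilyloxy)cyclopropanecarboxylate on C14 (ring C13–C12–C16; C14 and the silyloxy group cis, ester trans, C13 as in the target)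
Conditions: 20 (slow addition), CuOTf (as (CuOTf)2·C6H6, 5 mol %), 2,2'-isopropylidenebis[(4S)-4-tert-butyl-2-oxazoline] (6 mol %), CH2Cl2, rt
Reagents that add atoms: none
Why: Copper-carbene cyclopropanation picks the electron-rich silyl enol ether over the hindered tetrasubstituted alkene, transfers the (Z)-geometry stereospecifically, puts the ester trans for steric reasons, and the bis(oxazoline) ligand is expected to choose the alkene face and so set C13.

Step 15
Reactants: 21 the cyclopropane
Product: 22 1α,11-diol (both 4-methoxybenzyl ethers removed)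
Conditions: DDQ, CH2Cl2/pH 7 phosphate buffer, 0 °C
Reagents that add atoms: none
Why: Oxidative cleavage of 4-methoxybenzyl ethers by DDQ under buffered conditions should spare the silyl ethers, the benzyl ester and the acceptor-substituted cyclopropane.

Step 16
Reactants: 22 the diol
Product: 23 C9-carbaldehyde (C11 aldehyde) with free 1α-OH
Conditions: MnO2 (excess), CH2Cl2, rt
Reagents that add atoms: none
Why: Allylic oxidation with MnO2 converts only the allylic C11 carbinol and leaves the saturated C1 carbinol.

Step 17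
Reactants: 23 the hydroxy enal
Product: 24 1α-acetate of 23
Conditions: Ac2O, pyridine, DMAP (cat.), CH2Cl2, rt
Reagents that add atoms: acetic anhydride, CC(=O)OC(C)=O
Why: DMAP-catalysed acylation installs the C1 acetate of the target now that all hydride reductions are past.

Step 18
Reactants: 24 the enal acetate; 25 (benzyloxymethyl)triphenylphosphonium chloride
Product: 26 benzyl dienol ether C9–CH=CH–OCH2Ph (C11=C15, E/Z mixture)
Conditions: 25, KN(SiMe3)2, THF, −78 °C; then 24, −78 to 0 °C
Reagents that add atoms: none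
Why: Wittig olefination with the alkoxymethylene ylide homologates the aldehyde by the C15 carbon and gives the dienol ether directly; both alkene isomers lead to the same oxocarbenium ion later.

Step 19
Reactants: 26 the cyclopropane dienol ether
Product: 28 benzyl 1α-acetoxy-15-benzyloxy-6α,12-bis(tert-butyldimethylsilyloxy)-bicyclo[3.2.1]octene-16-carboxylate with rings C and D closed (C15/C16 epimers), via oxocarbenium triflate 27 (not isolated)
Conditions: Me3SiOTf (0.2 equiv), 2,6-di-tert-butyl-4-methylpyridine (0.3 equiv), 4 Å molecular sieves, CH2Cl2, −78 to −40 °C; Et3N quench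
Reagents that add atoms: none
Why: Proposed new method: Me3SiOTf silylates the benzyl ester carbonyl, the cyclopropane opens at its only doubly activated bond (C12–C16, between the silyloxy donor and the ester acceptor) to a C12 silyloxocarbenium ion and a C16 silyl ketene acetal, the α-carbon C11 of the dienol ether adds to C12, and the ketene acetal then adds to the resulting C15 benzyloxocarbenium ion with release of the silyl cation, so that C11–C12 and C15–C16 form at the expense of the cyclopropane bond in an isomerization. The closest known reaction type is the Lewis acid-catalysed formal [3+2] annulation of donor–acceptor cyclopropanes with enol ethers and silyl enol ethers (intermolecular, mostly with cyclopropane-1,1-diesters), together with the Lewis acid ring-opening and aldol chemistry of 2-silyloxycyclopropanecarboxylates; new here are the intramolecular bridging mode, the monoester and the dienol ether. The six-membered ring (C9, C8, C14, C13, C12, C11) closes in a 6-(enolexo)-exo-trig Mukaiyama–Prins step and the five-membered ring (C11, C12, C13, C16, C15) in a 5-(enolexo)-exo-trig Mukaiyama aldol step. C13 is carried over unchanged from the cyclopropane and decides on which face of ring B the two-carbon bridge is built; C11 must carry C15 cis to C16 for the aldol closure, and a trans adduct can return through proton loss to the dienol ether and re-addition; at C12 the silyloxy group should take the position anti to the C8=C9 bridge (equatorial on the new cyclohexene) in a compact transition state in which the C13 ketene acetal arm is already axial; C15 and C16 form as epimers that are erased later. The step needs α- over γ-attack of the dienol ether, which the ring B double bond secures because it holds C11 and C14 cis and γ-attack at C8 would give a four-membered ring, and it needs activation of the cyclopropane without protonolysis of the dienol ether, which the hindered pyridine base and the low temperature should secure.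

Step 20
Reactants: 28 the bicyclic benzyl ether benzyl ester
Product: 29 15-hydroxy-16-carboxylic acid (C15/C16 epimers)
Conditions: H2 (1 atm), Pd(OH)2 on carbon, EtOAc, rt
Reagents that add atoms: none
Why: Hydrogenolysis removes the benzyl ether and the benzyl ester together, while the tetrasubstituted C8=C9 alkene, the silyl ethers and the acetate should stay.

Step 21
Reactants: 29 the hydroxy acid
Product: 31 1α-acetoxy-6α,12-bis(tert-butyldimethylsilyloxy) 15-ketone with C16 as CH2, via keto acid 30 (not isolated)
Conditions: Dess–Martin periodinane, CH2Cl2, rt; then toluene, 60 °C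
Reagents that add atoms: none
Why: Dess–Martin oxidation gives a β-keto acid that decarboxylates on warming, which removes the activating group; C11 cannot epimerize because its enol would be a bridgehead alkene.

Step 22
Reactants: 31 the 15-ketone
Product: 32 16-methylene-15-ketone bis(silyl ether)
Conditions: paraformaldehyde, i-Pr2NH·CF3CO2H, CF3CO2H (cat.), THF, 65 °C
Reagents that add atoms: formaldehyde (as paraformaldehyde), C=O
Why: Mannich-type α-methylenation can occur only at C16, the single enolizable position, and elimination gives the exocyclic enone because an endocyclic one would violate Bredt's rule.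

Step 23
Reactants: 32 the bis(silyl ether)
Product: 33 target CNP0149338.1
Conditions: HF·pyridine, pyridine, THF, 0 °C to rt
Reagents that add atoms: none
Why: Acidic fluoride desilylation frees the C6 and C12 hydroxyls without base, so the acetate, the enone and the β-hydroxy ketone (no retro-aldol) should survive.

**Compound list**

1 | 3-ethoxy-2-methylcyclohex-2-en-1-one | CCOC1=C(C)C(=O)CCC1 | starting material
2 | 3-ethoxy-2,6-dimethylcyclohex-2-en-1-one (racemic) | CCOC1=C(C)C(=O)C(C)CC1 | intermediate (not isolated)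
3 | 3-ethoxy-2,6,6-trimethylcyclohex-2-en-1-one | CCOC1=C(C)C(=O)C(C)(C)CC1 | intermediate
4 | 3-ethoxy-2,6,6-trimethyl-1-vinylcyclohex-2-en-1-ol (racemic, as magnesium alkoxide) | CCOC1=C(C)C(O)(C=C)C(C)(C)CC1 | intermediate (not isolated)
5 | 2,4,4-trimethyl-3-vinylcyclohex-2-en-1-one | C=CC1=C(C)C(=O)CCC1(C)C | intermediate
6 | (S)-2,4,4-trimethyl-3-vinylcyclohex-2-en-1-ol | CC1(C)CC[C@H](O)C(C)=C1C=C | intermediate
7 | (S)-1-(4-methoxybenzyloxy)-2,4,4-trimethyl-3-vinylcyclohex-2-ene | CC1(C)CC[C@H](OCc2ccc(OC)cc2)C(C)=C1C=C | intermediate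
8 | dimethyl acetylenedicarboxylate | COC(=O)C#CC(=O)OC | starting material
9 | dimethyl 1α-(4-methoxybenzyloxy)-4,4,10α-trimethyldecalin-5,8-diene-8,9-dicarboxylate | COC(=O)C3=C(C(=O)OC)CC=C1C(C)(C)CC[C@H](OCc2ccc(OC)cc2)[C@@]31C | intermediate
10 | 6β-hydroxy-5β-H diester | COC(=O)C3=C(C(=O)OC)C[C@@H](O)[C@@H]1C(C)(C)CC[C@H](OCc2ccc(OC)cc2)[C@@]31C | intermediate
11 | 6-oxo-5β-H diester | COC(=O)C3=C(C(=O)OC)CC(=O)[C@@H]1C(C)(C)CC[C@H](OCc2ccc(OC)cc2)[C@@]31C | intermediate
12 | 6α,11,14-triol | OCC3=C(CO)C[C@H](O)[C@@H]1C(C)(C)CC[C@H](OCc2ccc(OC)cc2)[C@@]31C | intermediate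
13 | 11,14-O-(4-methoxybenzylidene) acetal (acetal carbon unassigned) | C4C3=C(COC(c5ccc(OC)cc5)O4)C[C@H](O)[C@@H]1C(C)(C)CC[C@H](OCc2ccc(OC)cc2)[C@@]31C | intermediate
14 | 11-O-(4-methoxybenzyl) ether, 14-OH and 6α-OH free | COc4ccc(COCC3=C(CO)C[C@H](O)[C@@H]1C(C)(C)CC[C@H](OCc2ccc(OC)cc2)[C@@]31C)cc4 | intermediate
15 | 14-bromide | COc4ccc(COCC3=C(CBr)C[C@H](O)[C@@H]1C(C)(C)CC[C@H](OCc2ccc(OC)cc2)[C@@]31C)cc4 | intermediate
16 | acetaldehyde N,N-dimethylhydrazone | CC=NN(C)C | starting material
17 | N,N-dimethylhydrazone of 18 | COc4ccc(COCC3=C(CCC=NN(C)C)C[C@H](O)[C@@H]1C(C)(C)CC[C@H](OCc2ccc(OC)cc2)[C@@]31C)cc4 | intermediate (not isolated)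
18 | C8-(3-oxopropyl) aldehyde | COc4ccc(COCC3=C(CCC=O)C[C@H](O)[C@@H]1C(C)(C)CC[C@H](OCc2ccc(OC)cc2)[C@@]31C)cc4 | intermediate
19 | (Z)-silyl enol ether, 6α-silyl ether | COc4ccc(COCC3=C(C/C=C\O[Si](C)(C)C(C)(C)C)C[C@H](O[Si](C)(C)C(C)(C)C)[C@@H]1C(C)(C)CC[C@H](OCc2ccc(OC)cc2)[C@@]31C)cc4 | intermediate
20 | benzyl diazoacetate | [N-]=[N+]=CC(=O)OCc1ccccc1 | starting material
21 | benzyl 2-silyloxycyclopropanecarboxylate (C13–C12–C16 ring) | COc4ccc(COCC3=C(C[C@H]5[C@@H](O[Si](C)(C)C(C)(C)C)[C@@H]5C(=O)OCc6ccccc6)C[C@H](O[Si](C)(C)C(C)(C)C)[C@@H]1C(C)(C)CC[C@H](OCc2ccc(OC)cc2)[C@@]31C)cc4 | intermediate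
22 | 1α,11-diol | OCC3=C(C[C@H]5[C@@H](O[Si](C)(C)C(C)(C)C)[C@@H]5C(=O)OCc6ccccc6)C[C@H](O[Si](C)(C)C(C)(C)C)[C@@H]1C(C)(C)CC[C@H](O)[C@@]31C | intermediate
23 | C11 aldehyde, 1α-OH | O=CC3=C(C[C@H]5[C@@H](O[Si](C)(C)C(C)(C)C)[C@@H]5C(=O)OCc6ccccc6)C[C@H](O[Si](C)(C)C(C)(C)C)[C@@H]1C(C)(C)CC[C@H](O)[C@@]31C | intermediate
24 | C11 aldehyde, 1α-acetate | O=CC3=C(C[C@H]5[C@@H](O[Si](C)(C)C(C)(C)C)[C@@H]5C(=O)OCc6ccccc6)C[C@H](O[Si](C)(C)C(C)(C)C)[C@@H]1C(C)(C)CC[C@H](OC(C)=O)[C@@]31C | intermediate
25 | (benzyloxymethyl)triphenylphosphonium chloride | [Cl-].c1ccccc1COC[P+](c1ccccc1)(c1ccccc1)c1ccccc1 | starting material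
26 | benzyl dienol ether with cyclopropane (E/Z at C11=C15) | C(OCc7ccccc7)=CC3=C(C[C@H]5[C@@H](O[Si](C)(C)C(C)(C)C)[C@@H]5C(=O)OCc6ccccc6)C[C@H](O[Si](C)(C)C(C)(C)C)[C@@H]1C(C)(C)CC[C@H](OC(C)=O)[C@@]31C | intermediate
27 | ring C oxocarbenium triflate with C16 silyl ketene acetal | C(=[O+]Cc7ccccc7)[C@@H]2C3=C(C[C@H](C=C(OCc6ccccc6)O[Si](C)(C)C)[C@@H]2O[Si](C)(C)C(C)(C)C)C[C@H](O[Si](C)(C)C(C)(C)C)[C@@H]1C(C)(C)CC[C@H](OC(C)=O)[C@@]31C.[O-]S(=O)(=O)C(F)(F)F | intermediate (not isolated)
28 | 15-benzyloxy-16-benzyl ester bicyclo[3.2.1]octene (C15/C16 epimers) | O=C(OCc6ccccc6)C1C(OCc7ccccc7)[C@@H]2C3=C(C[C@H]1[C@@H]2O[Si](C)(C)C(C)(C)C)C[C@H](O[Si](C)(C)C(C)(C)C)[C@@H]1C(C)(C)CC[C@H](OC(C)=O)[C@@]31C | intermediate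
29 | 15-hydroxy-16-carboxylic acid | OC(=O)C1C(O)[C@@H]2C3=C(C[C@H]1[C@@H]2O[Si](C)(C)C(C)(C)C)C[C@H](O[Si](C)(C)C(C)(C)C)[C@@H]1C(C)(C)CC[C@H](OC(C)=O)[C@@]31C | intermediate
30 | 15-oxo-16-carboxylic acid | OC(=O)C1C(=O)[C@@H]2C3=C(C[C@H]1[C@@H]2O[Si](C)(C)C(C)(C)C)C[C@H](O[Si](C)(C)C(C)(C)C)[C@@H]1C(C)(C)CC[C@H](OC(C)=O)[C@@]31C | intermediate (not isolated)
31 | 15-ketone, 6α,12-bis(silyl ether), 1α-acetate | C1C(=O)[C@@H]2C3=C(C[C@H]1[C@@H]2O[Si](C)(C)C(C)(C)C)C[C@H](O[Si](C)(C)C(C)(C)C)[C@@H]1C(C)(C)CC[C@H](OC(C)=O)[C@@]31C | intermediate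
32 | 16-methylene-15-ketone bis(silyl ether) | C=C1C(=O)[C@@H]2C3=C(C[C@H]1[C@@H]2O[Si](C)(C)C(C)(C)C)C[C@H](O[Si](C)(C)C(C)(C)C)[C@@H]1C(C)(C)CC[C@H](OC(C)=O)[C@@]31C | intermediate
33 | CNP0149338.1 | C=C1C(=O)[C@@H]2C3=C(C[C@H]1[C@@H]2O)C[C@H](O)[C@@H]1C(C)(C)CC[C@H](OC(C)=O)[C@@]31C | target

**Step count and risks**

Total step count: 23. Longest linear sequence: 23 steps (from 1; compounds 8, 16, 20 and 25 are purchased).

Steps most likely to fail:

1. Step 19 (Proposed new method). The cascade may stop after the first C–C bond, or the opened cyclopropane may lose a proton next to the oxocarbenium ion, which gives an enol ether and erases C13; protonolysis of the dienol ether is a further risk. Fallback with known chemistry, setting out from 26 and returning at 31: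
   - Fluoride-induced ring opening (Et3N·3HF, THF) of the silyloxycyclopropane would give the γ-oxo ester F1.
   - BF3·OEt2 at −78 °C would close ring C by intramolecular Mukaiyama-type aldol addition of the dienol ether to the aldehyde, giving after aqueous work-up the hydroxy aldehyde F2.
   - Silylation (t-BuMe2SiOTf, 2,6-lutidine) would give the silyl ether F3, Pinnick oxidation (NaClO2, NaH2PO4, 2-methyl-2-butene) the acid F4, and esterification (Me3SiCHN2, MeOH) the methyl ester F5.
   - A Dieckmann condensation (KN(SiMe3)2, THF) would then close ring D to the keto ester F6. It should be regioselective because only attack of the C16 ester enolate on the C15 ester gives an enolizable β-keto ester, and C11 can epimerize to the reactive cis isomer.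
   - Hydrogenolysis (H2, Pd on carbon) and decarboxylation through 30 would deliver 31.

2. Step 14. Facial control by the catalyst at C13 is remote from the decalin stereocentres and may be poor, geometric isomers of the enol ether may respond differently, and the carbene may dimerize. Fallback, setting out from 19 and returning at 21: cyclopropanation with 20 under the achiral catalyst Rh2(OAc)4, with no attempt at facial control, should give 21 together with the epimeric cyclopropane F7, of opposite configuration at C12, C13 and C16. Because the decalin is a single enantiomer the two are diastereomers and would be separated by preparative HPLC, 21 re-entering at step 15.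

3. Step 10. Regioselectivity of the reductive acetal cleavage may be poor, which would leave the wrong hydroxyl free. Fallback, setting out from 12 and returning at 14: selective silylation of the less hindered C14 hydroxyl (t-BuMe2SiCl, imidazole, CH2Cl2, −20 °C) would give the monosilyl ether F8, 4-methoxybenzylation of the C11 hydroxyl (4-methoxybenzyl trichloroacetimidate, La(OTf)3 cat.) the mixed ether F9, and desilylation (Bu4NF, THF) would give 14.

Further compounds
F1 | step 19 | γ-oxo benzyl ester with benzyl dienol ether (opened cyclopropane) | C(OCc7ccccc7)=CC3=C(C[C@H](CC(=O)OCc6ccccc6)C=O)C[C@H](O[Si](C)(C)C(C)(C)C)[C@@H]1C(C)(C)CC[C@H](OC(C)=O)[C@@]31C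
F2 | step 19 | ring C hydroxy aldehyde (C11–C12 bond formed) | O=C[C@@H]2C3=C(C[C@H](CC(=O)OCc6ccccc6)[C@@H]2O)C[C@H](O[Si](C)(C)C(C)(C)C)[C@@H]1C(C)(C)CC[C@H](OC(C)=O)[C@@]31C
F3 | step 19 | 12-silyl ether of F2 | O=C[C@@H]2C3=C(C[C@H](CC(=O)OCc6ccccc6)[C@@H]2O[Si](C)(C)C(C)(C)C)C[C@H](O[Si](C)(C)C(C)(C)C)[C@@H]1C(C)(C)CC[C@H](OC(C)=O)[C@@]31C
F4 | step 19 | C15 carboxylic acid | OC(=O)[C@@H]2C3=C(C[C@H](CC(=O)OCc6ccccc6)[C@@H]2O[Si](C)(C)C(C)(C)C)C[C@H](O[Si](C)(C)C(C)(C)C)[C@@H]1C(C)(C)CC[C@H](OC(C)=O)[C@@]31C
F5 | step 19 | C15 methyl ester | COC(=O)[C@@H]2C3=C(C[C@H](CC(=O)OCc6ccccc6)[C@@H]2O[Si](C)(C)C(C)(C)C)C[C@H](O[Si](C)(C)C(C)(C)C)[C@@H]1C(C)(C)CC[C@H](OC(C)=O)[C@@]31C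
F6 | step 19 | benzyl 15-oxo-16-carboxylate (bicyclic β-keto ester) | O=C(OCc6ccccc6)C1C(=O)[C@@H]2C3=C(C[C@H]1[C@@H]2O[Si](C)(C)C(C)(C)C)C[C@H](O[Si](C)(C)C(C)(C)C)[C@@H]1C(C)(C)CC[C@H](OC(C)=O)[C@@]31C
F7 | step 14 | cyclopropane diastereomer of 21 (opposite at C12, C13, C16) | COc4ccc(COCC3=C(C[C@@H]5[C@H](O[Si](C)(C)C(C)(C)C)[C@H]5C(=O)OCc6ccccc6)C[C@H](O[Si](C)(C)C(C)(C)C)[C@@H]1C(C)(C)CC[C@H](OCc2ccc(OC)cc2)[C@@]31C)cc4
F8 | step 10 | 14-O-silyl ether of triol 12 | OCC3=C(CO[Si](C)(C)C(C)(C)C)C[C@H](O)[C@@H]1C(C)(C)CC[C@H](OCc2ccc(OC)cc2)[C@@]31C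
F9 | step 10 | 11-O-(4-methoxybenzyl) 14-O-silyl ether | COc4ccc(COCC3=C(CO[Si](C)(C)C(C)(C)C)C[C@H](O)[C@@H]1C(C)(C)CC[C@H](OCc2ccc(OC)cc2)[C@@]31C)cc4
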